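**Plan**
1. Retrosynthesis: after the seven phenols are masked as benzyl ethers, the O1–C2 bond of the pyranone ring (ring C) is cut first. O1–C2–C3–C4(=O) is a β-aryloxy ketone, so its parent is the 2'-hydroxychalcone of ring A (phenol O1 ortho to the C4 acyl group); this is the ring closure flavonoid biosynthesis itself uses.
2. A tert-butoxycarbonyl group on C3 serves as a removable activating group; the alkylidene β-ketoester is cut at C2=C3 (benzaldehyde) and at C3–CO2tBu back to a hexasubstituted acetophenone.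
3. Next the two ring A–CH2 bonds are cut (aryl iodide + benzylzinc), then the CH2–aryl bonds inside the side chains (benzyl bromide + one formyl arylboronate, used twice).
4. Forward: the two-ring and three-ring benzyl bromides grow on one iterative line. 4,6-Bis(benzyloxy)-2-hydroxyacetophenone is iodinated and benzylated first ortho to its free OH (later C8), then at the last free carbon (later C6). Claisen and Knoevenagel steps follow, ring C is closed last, and one hydrogenolysis frees the phenols.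
5. Regio- and stereochemistry: the one phenol that stays free throughout (hydrogen-bonded to the ketone) directs the first iodination and is the only oxygen able to close ring C. C2 (S) is set in that closure by a cinchona-derived bifunctional thiourea and meets no base afterwards.

Key step: step 14

Assumption: of the two pseudo-enantiomeric cinchona thioureas, the quinidine-derived one is taken to give the 2S series; if the sense of induction is the opposite, the quinine-derived catalyst replaces it and nothing else changes.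

Abbreviations in names: "D-benzyl" = 2-(benzyloxy)-5-[2-(benzyloxy)benzyl]benzyl (two-ring side chain); "T-benzyl" = 2-(benzyloxy)-5-{2-(benzyloxy)-5-[2-(benzyloxy)benzyl]benzyl}benzyl (three-ring side chain).

**Route**

Step 1
Reactants: 1 2-(benzyloxy)-5-bromobenzaldehyde
Product: 2 2-(benzyloxy)-5-(4,4,5,5-tetramethyl-1,3,2-dioxaborolan-2-yl)benzaldehyde
Conditions: B2pin2 (1.1 equiv), PdCl2(dppf) (3 mol %), KOAc (3 equiv), 1,4-dioxane, 90 °C
Reagents that add atoms: bis(pinacolato)diboron, CC1(C)OB(OC1(C)C)B1OC(C)(C)C(C)(C)O1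
Why: Miyaura borylation of an aryl bromide, in which the weak base KOAc leaves the aldehyde and the benzyl ether untouched.

Step 2
Reactants: 3 1-(benzyloxy)-2-(bromomethyl)benzene; 2 2-(benzyloxy)-5-(4,4,5,5-tetramethyl-1,3,2-dioxaborolan-2-yl)benzaldehyde
Product: 4 2-(benzyloxy)-5-[2-(benzyloxy)benzyl]benzaldehyde
Conditions: Pd(PPh3)4 (3 mol %), K2CO3 (2 equiv), THF/H2O 4:1, 65 °C
Reagents that add atoms: none
Why: Suzuki–Miyaura coupling of a benzylic bromide with an arylboronic ester should give the diarylmethane, since oxidative addition into the benzylic C–Br bond is fast and the aldehyde is inert.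

Step 3
Reactants: 4 2-(benzyloxy)-5-[2-(benzyloxy)benzyl]benzaldehyde
Product: 5 {2-(benzyloxy)-5-[2-(benzyloxy)benzyl]phenyl}methanol
Conditions: NaBH4 (0.6 equiv), THF/MeOH 1:1, 0 °C
Reagents that add atoms: none
Why: Chemoselective borohydride reduction of the aldehyde to the benzylic alcohol.

Step 4
Reactants: 5 {2-(benzyloxy)-5-[2-(benzyloxy)benzyl]phenyl}methanol
Product: 6 1-(benzyloxy)-4-[2-(benzyloxy)benzyl]-2-(bromomethyl)benzene (D-benzyl bromide)
Conditions: PBr3 (0.4 equiv), CH2Cl2, 0 °C; used promptly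
Reagents that add atoms: phosphorus tribromide, BrP(Br)Br
Why: Conversion of a benzylic alcohol into the bromide through its phosphite ester (SN2 by bromide), conditions under which aryl benzyl ethers should survive.

Step 5
Reactants: 6 1-(benzyloxy)-4-[2-(benzyloxy)benzyl]-2-(bromomethyl)benzene; 2 2-(benzyloxy)-5-(4,4,5,5-tetramethyl-1,3,2-dioxaborolan-2-yl)benzaldehyde
Product: 7 2-(benzyloxy)-5-{2-(benzyloxy)-5-[2-(benzyloxy)benzyl]benzyl}benzaldehyde
Conditions: Pd(PPh3)4 (3 mol %), K2CO3 (2 equiv), THF/H2O 4:1, 65 °C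
Reagents that add atoms: none
Why: The same benzylic Suzuki–Miyaura coupling as in step 2 adds the third ring with the same ortho/para pattern.

Step 6
Reactants: 7 2-(benzyloxy)-5-{2-(benzyloxy)-5-[2-(benzyloxy)benzyl]benzyl}benzaldehyde
Product: 8 (2-(benzyloxy)-5-{2-(benzyloxy)-5-[2-(benzyloxy)benzyl]benzyl}phenyl)methanol
Conditions: NaBH4 (0.6 equiv), THF/MeOH 1:1, 0 °C
Reagents that add atoms: none
Why: Borohydride reduction of the aldehyde, as in step 3.

Step 7
Reactants: 8 (2-(benzyloxy)-5-{2-(benzyloxy)-5-[2-(benzyloxy)benzyl]benzyl}phenyl)methanol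
Product: 9 1-(benzyloxy)-4-{2-(benzyloxy)-5-[2-(benzyloxy)benzyl]benzyl}-2-(bromomethyl)benzene (T-benzyl bromide)
Conditions: PBr3 (0.4 equiv), CH2Cl2, 0 °C; used promptly
Reagents that add atoms: phosphorus tribromide, BrP(Br)Br
Why: Benzylic alcohol to bromide, as in step 4.

Step 8
Reactants: 10 1-[4,6-bis(benzyloxy)-2-hydroxyphenyl]ethanone
Product: 11 1-[4,6-bis(benzyloxy)-2-hydroxy-3-iodophenyl]ethanone
Conditions: BnMe3N ICl2 (1.05 equiv), NaHCO3 (2 equiv), CH2Cl2/MeOH 5:2, 25 °C
Reagents that add atoms: benzyltrimethylammonium dichloroiodate, C[N+](C)(C)Cc1ccccc1.Cl[I-]Cl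
Why: Electrophilic aromatic iodination directed by the free, hydrogen-bonded phenol to its ortho carbon C3, the known preference of 2-hydroxy-4,6-dialkoxyacetophenones; C5 between two benzyloxy groups is the more hindered site.

Step 9
Reactants: 6 1-(benzyloxy)-4-[2-(benzyloxy)benzyl]-2-(bromomethyl)benzene; 11 1-[4,6-bis(benzyloxy)-2-hydroxy-3-iodophenyl]ethanone
Product: 13 1-[4,6-bis(benzyloxy)-3-(D-benzyl)-2-hydroxyphenyl]ethanone, via D-benzylzinc bromide 12 (not isolated)
Conditions: 6, Zn dust (1.5 equiv), LiCl (1.5 equiv), THF, 25 °C; then this solution (1.5 equiv) added over 1 h to 11, Pd(OAc)2 (2 mol %), SPhos (4 mol %), THF, 25 °C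
Reagents that add atoms: none
Why: LiCl-assisted zinc insertion into the benzylic bromide followed by Negishi coupling, a reaction type that tolerates ketones and, with slow addition, free phenols, should join ring A to the two-ring chain next to the free OH.

Step 10
Reactants: 13 1-[4,6-bis(benzyloxy)-3-(D-benzyl)-2-hydroxyphenyl]ethanone
Product: 14 1-[4,6-bis(benzyloxy)-3-(D-benzyl)-2-hydroxy-5-iodophenyl]ethanone
Conditions: N-iodosuccinimide (1.1 equiv), DMF, 0 to 25 °C
Reagents that add atoms: N-iodosuccinimide, O=C1CCC(=O)N1I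
Why: Electrophilic iodination at C5, the only free carbon of ring A (para to the free OH, ortho to both benzyloxy groups) and far more electron-rich than the alkoxyarene rings of the chain, which need acid activation to react with this reagent.

Step 11
Reactants: 9 1-(benzyloxy)-4-{2-(benzyloxy)-5-[2-(benzyloxy)benzyl]benzyl}-2-(bromomethyl)benzene; 14 1-[4,6-bis(benzyloxy)-3-(D-benzyl)-2-hydroxy-5-iodophenyl]ethanone
Product: 16 1-[4,6-bis(benzyloxy)-3-(D-benzyl)-5-(T-benzyl)-2-hydroxyphenyl]ethanone, via T-benzylzinc bromide 15 (not isolated)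
Conditions: 9, Zn dust (1.5 equiv), LiCl (1.5 equiv), THF, 25 °C; then this solution (1.5 equiv) added over 1 h to 14, Pd(OAc)2 (5 mol %), SPhos (10 mol %), THF, 50 °C
Reagents that add atoms: none
Why: Negishi coupling with a bulky biarylphosphine ligand, a combination suited to di-ortho-substituted aryl halides, should place the three-ring chain between the two benzyloxy groups.

Step 12
Reactants: 16 1-[4,6-bis(benzyloxy)-3-(D-benzyl)-5-(T-benzyl)-2-hydroxyphenyl]ethanone
Product: 17 tert-butyl 3-[4,6-bis(benzyloxy)-3-(D-benzyl)-5-(T-benzyl)-2-hydroxyphenyl]-3-oxopropanoate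
Conditions: LiN(SiMe3)2 (3.3 equiv), THF, −78 °C; Boc2O (1.5 equiv), −78 to 0 °C; then 1 M HCl, 0 °C
Reagents that add atoms: di-tert-butyl dicarbonate, CC(C)(C)OC(=O)OC(=O)OC(C)(C)C
Why: Claisen-type C-acylation of the methyl ketone enolate within the phenoxide–enolate dianion (the carbon terminus is the more nucleophilic site, the third equivalent of base takes up the acidic product), giving an ester too bulky to lactonise onto the neighbouring phenol.

Step 13
Reactants: 17 tert-butyl 3-[4,6-bis(benzyloxy)-3-(D-benzyl)-5-(T-benzyl)-2-hydroxyphenyl]-3-oxopropanoate; 18 benzaldehyde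
Product: 19 tert-butyl 2-[4,6-bis(benzyloxy)-3-(D-benzyl)-5-(T-benzyl)-2-hydroxybenzoyl]-3-phenylprop-2-enoate (E/Z mixture)
Conditions: piperidine (10 mol %), AcOH (10 mol %), 4 Å molecular sieves, toluene, 25–40 °C
Reagents that add atoms: none
Why: Knoevenagel condensation of the β-ketoester with benzaldehyde under a weakly basic buffer, in which the phenol stays hydrogen-bonded to the ketone and should not yet add to the new alkene; both alkene isomers are carried on.

Step 14
Reactants: 19 tert-butyl 2-[4,6-bis(benzyloxy)-3-(D-benzyl)-5-(T-benzyl)-2-hydroxybenzoyl]-3-phenylprop-2-enoate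
Product: 21 (2S)-5,7-bis(benzyloxy)-8-(D-benzyl)-6-(T-benzyl)-2-phenylchroman-4-one, via tert-butyl (2S)-flavanone-3-carboxylate 20 (not isolated)
Conditions: thiourea from 9-amino(9-deoxy)-epi-quinidine and 3,5-bis(trifluoromethyl)phenyl isothiocyanate (10 mol %), toluene, −25 °C; then TsOH·H2O (0.5 equiv), 80 °C
Reagents that add atoms: none
Why: The quinuclidine nitrogen of the bifunctional catalyst deprotonates the single free phenol (the later O1) while the thiourea binds the two carbonyl groups of the alkylidene β-ketoester, and the phenoxide adds to the benzylic β-carbon in an intramolecular oxa-Michael addition that copies the chalcone-to-flavanone cyclisation of flavonoid biosynthesis; protonation of the enolate gives 20. The closest known reaction type is the cinchona-thiourea-catalysed oxa-conjugate addition of 2-hydroxyaryl alkylidene β-ketoesters with acid decarboxylation in the same pot. Ring C closes in the 6-endo-trig mode by formation of the O1–C2 bond. The new stereocentre C2 is controlled by the catalyst alone, which holds the hydrogen-bonded alkylidene so that one face is open to the phenoxide; the C3 centre of 20 does not matter, because TsOH cleaves the tert-butyl ester to isobutene and the β-keto acid loses CO2. The step needs regioselectivity between the two oxygens ortho to the carbonyl, secured because only the oxygen next to the two-ring chain is free and the other is a benzyl ether, and enantioselectivity, secured by the tert-butyl ester, which gives the two-point binding site and enough electrophilicity for the addition to run cold without background reaction. The acid that starts the decarboxylation also protonates the amine catalyst, so the configured and now only singly activated flavanone should not reopen.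

Step 15
Reactants: 21 (2S)-5,7-bis(benzyloxy)-8-(D-benzyl)-6-(T-benzyl)-2-phenylchroman-4-one
Product: 22 Sarmentosumin D, (2S)-5,7-dihydroxy-8-[2-hydroxy-5-(2-hydroxybenzyl)benzyl]-6-{2-hydroxy-5-[2-hydroxy-5-(2-hydroxybenzyl)benzyl]benzyl}-2-phenylchroman-4-one
Conditions: H2 (1 atm), Pd/C (10 wt %), EtOAc/MeOH 1:1, 25 °C
Reagents that add atoms: none
Why: Hydrogenolysis of the seven aryl benzyl ethers under neutral conditions, in which the cyclic benzylic C2–O1 bond and the aryl ketone react much more slowly and C2 meets no base that could open the ring.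

**Compound list**

1 | 2-(benzyloxy)-5-bromobenzaldehyde | O=Cc1cc(Br)ccc1OCc1ccccc1 | starting material
2 | 2-(benzyloxy)-5-(4,4,5,5-tetramethyl-1,3,2-dioxaborolan-2-yl)benzaldehyde | O=Cc1cc(B2OC(C)(C)C(C)(C)O2)ccc1OCc1ccccc1 | intermediate
3 | 1-(benzyloxy)-2-(bromomethyl)benzene | BrCc1ccccc1OCc1ccccc1 | starting material
4 | 2-(benzyloxy)-5-[2-(benzyloxy)benzyl]benzaldehyde | O=Cc1cc(Cc2ccccc2OCc2ccccc2)ccc1OCc1ccccc1 | intermediate
5 | {2-(benzyloxy)-5-[2-(benzyloxy)benzyl]phenyl}methanol | OCc1cc(Cc2ccccc2OCc2ccccc2)ccc1OCc1ccccc1 | intermediate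
6 | 1-(benzyloxy)-4-[2-(benzyloxy)benzyl]-2-(bromomethyl)benzene (D-benzyl bromide) | BrCc1cc(Cc2ccccc2OCc2ccccc2)ccc1OCc1ccccc1 | intermediate
7 | 2-(benzyloxy)-5-{2-(benzyloxy)-5-[2-(benzyloxy)benzyl]benzyl}benzaldehyde | O=Cc1cc(Cc2cc(Cc3ccccc3OCc3ccccc3)ccc2OCc2ccccc2)ccc1OCc1ccccc1 | intermediate
8 | (2-(benzyloxy)-5-{2-(benzyloxy)-5-[2-(benzyloxy)benzyl]benzyl}phenyl)methanol | OCc1cc(Cc2cc(Cc3ccccc3OCc3ccccc3)ccc2OCc2ccccc2)ccc1OCc1ccccc1 | intermediate
9 | 1-(benzyloxy)-4-{2-(benzyloxy)-5-[2-(benzyloxy)benzyl]benzyl}-2-(bromomethyl)benzene (T-benzyl bromide) | BrCc1cc(Cc2cc(Cc3ccccc3OCc3ccccc3)ccc2OCc2ccccc2)ccc1OCc1ccccc1 | intermediate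
10 | 1-[4,6-bis(benzyloxy)-2-hydroxyphenyl]ethanone | CC(=O)c1c(O)cc(OCc2ccccc2)cc1OCc1ccccc1 | starting material
11 | 1-[4,6-bis(benzyloxy)-2-hydroxy-3-iodophenyl]ethanone | CC(=O)c1c(O)c(I)c(OCc2ccccc2)cc1OCc1ccccc1 | intermediate
12 | D-benzylzinc bromide, {2-(benzyloxy)-5-[2-(benzyloxy)benzyl]benzyl}zinc bromide | Br[Zn]Cc1cc(Cc2ccccc2OCc2ccccc2)ccc1OCc1ccccc1 | intermediate
13 | 1-[4,6-bis(benzyloxy)-3-(D-benzyl)-2-hydroxyphenyl]ethanone | CC(=O)c1c(O)c(Cc2cc(Cc3ccccc3OCc3ccccc3)ccc2OCc2ccccc2)c(OCc2ccccc2)cc1OCc1ccccc1 | intermediate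
14 | 1-[4,6-bis(benzyloxy)-3-(D-benzyl)-2-hydroxy-5-iodophenyl]ethanone | CC(=O)c1c(O)c(Cc2cc(Cc3ccccc3OCc3ccccc3)ccc2OCc2ccccc2)c(OCc2ccccc2)c(I)c1OCc1ccccc1 | intermediate
15 | T-benzylzinc bromide, (2-(benzyloxy)-5-{2-(benzyloxy)-5-[2-(benzyloxy)benzyl]benzyl}benzyl)zinc bromide | Br[Zn]Cc1cc(Cc2cc(Cc3ccccc3OCc3ccccc3)ccc2OCc2ccccc2)ccc1OCc1ccccc1 | intermediate
16 | 1-[4,6-bis(benzyloxy)-3-(D-benzyl)-5-(T-benzyl)-2-hydroxyphenyl]ethanone | CC(=O)c1c(O)c(Cc2cc(Cc3ccccc3OCc3ccccc3)ccc2OCc2ccccc2)c(OCc2ccccc2)c(Cc2cc(Cc3cc(Cc4ccccc4OCc4ccccc4)ccc3OCc3ccccc3)ccc2OCc2ccccc2)c1OCc1ccccc1 | intermediate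
17 | tert-butyl 3-[4,6-bis(benzyloxy)-3-(D-benzyl)-5-(T-benzyl)-2-hydroxyphenyl]-3-oxopropanoate | CC(C)(C)OC(=O)CC(=O)c1c(O)c(Cc2cc(Cc3ccccc3OCc3ccccc3)ccc2OCc2ccccc2)c(OCc2ccccc2)c(Cc2cc(Cc3cc(Cc4ccccc4OCc4ccccc4)ccc3OCc3ccccc3)ccc2OCc2ccccc2)c1OCc1ccccc1 | intermediate
18 | benzaldehyde | O=Cc1ccccc1 | starting material
19 | tert-butyl 2-[4,6-bis(benzyloxy)-3-(D-benzyl)-5-(T-benzyl)-2-hydroxybenzoyl]-3-phenylprop-2-enoate (E/Z mixture) | CC(C)(C)OC(=O)C(=Cc1ccccc1)C(=O)c1c(O)c(Cc2cc(Cc3ccccc3OCc3ccccc3)ccc2OCc2ccccc2)c(OCc2ccccc2)c(Cc2cc(Cc3cc(Cc4ccccc4OCc4ccccc4)ccc3OCc3ccccc3)ccc2OCc2ccccc2)c1OCc1ccccc1 | intermediate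
20 | tert-butyl (2S)-5,7-bis(benzyloxy)-8-(D-benzyl)-6-(T-benzyl)-4-oxo-2-phenylchromane-3-carboxylate (C3 epimers and enol in equilibrium) | O=C1C(C(=O)OC(C)(C)C)[C@@H](c2ccccc2)Oc2c(Cc3cc(Cc4ccccc4OCc4ccccc4)ccc3OCc3ccccc3)c(OCc3ccccc3)c(Cc3cc(Cc4cc(Cc5ccccc5OCc5ccccc5)ccc4OCc4ccccc4)ccc3OCc3ccccc3)c(OCc3ccccc3)c21 | intermediate
21 | (2S)-5,7-bis(benzyloxy)-8-(D-benzyl)-6-(T-benzyl)-2-phenylchroman-4-one | O=C1C[C@@H](c2ccccc2)Oc2c(Cc3cc(Cc4ccccc4OCc4ccccc4)ccc3OCc3ccccc3)c(OCc3ccccc3)c(Cc3cc(Cc4cc(Cc5ccccc5OCc5ccccc5)ccc4OCc4ccccc4)ccc3OCc3ccccc3)c(OCc3ccccc3)c21 | intermediate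
22 | Sarmentosumin D | O=C1C[C@@H](c2ccccc2)Oc2c(Cc3cc(Cc4ccccc4O)ccc3O)c(O)c(Cc3cc(Cc4cc(Cc5ccccc5O)ccc4O)ccc3O)c(O)c21 | target

**Totals and risks**

Total step count: 15. Longest linear sequence: 12 steps (steps 1–7, then 11–15; compounds 1 → 2 → 4 → 5 → 6 → 7 → 8 → 9 → 16 → 17 → 19 → 21 → 22).

Three steps most likely to fail:

Step 14. The facial selectivity of the oxa-Michael addition may be poor, because the aroyl group is flanked by OH and OBn and twisted out of the plane on which the catalyst must act. Benzyl groups may also be lost or migrate during the hot acidic decarboxylation. The fallback sets out from 16 and comes back at 21. Heating 16 with N,N-dimethylformamide dimethyl acetal in toluene should give the enaminone (E)-3-(dimethylamino)-1-[4,6-bis(benzyloxy)-3-(D-benzyl)-5-(T-benzyl)-2-hydroxyphenyl]prop-2-en-1-one F1. HCl in CH2Cl2 should close it, with loss of dimethylamine, to the chromone 5,7-bis(benzyloxy)-8-(D-benzyl)-6-(T-benzyl)-4H-chromen-4-one F2. Asymmetric conjugate addition of phenylboronic acid to F2 should then give 21, using Pd(OCOCF3)2 and the enantiomer of the tert-butyl pyridine-oxazoline ligand that leads to the 2S series (NH4PF6, H2O, 1,2-dichloroethane, 60 °C). In this variant ring C is closed by condensation and C2 is set by C–C bond formation, so neither the ester nor the acid treatment is needed.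

Step 11. Oxidative addition and transmetalation may be slow at an iodide flanked by two benzyloxy groups, so that proto-deiodination and homocoupling of the zinc reagent take over. The fallback sets out from 13 (together with alcohol 8) and comes back at 16, and it makes no new compound (F0). It is a dehydrative Friedel–Crafts benzylation of 13 with the three-ring benzylic alcohol 8 under Sc(OTf)3 (5 mol %) in CH2Cl2 at 0–25 °C. The ortho-alkoxybenzyl cation from 8 should be trapped at C5 of ring A, the only free carbon of the phloroglucinol ring and far more nucleophilic than any alkoxyarene ring of the chains. Steps 7 and 10 then fall away.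

Step 13. The amine may already promote an unselective oxa-Michael addition of the free phenol during the condensation, which would carry racemic ring-closed material into step 14. The fallback sets out from 16 and comes back at 21 by a stereospecific closure of ring C. C-benzoylation of the phenoxide–enolate dianion of 16 (LiN(SiMe3)2, PhCOCl, THF, −78 °C) should give the 1,3-diketone 1-[4,6-bis(benzyloxy)-3-(D-benzyl)-5-(T-benzyl)-2-hydroxyphenyl]-3-phenylpropane-1,3-dione F3. Asymmetric transfer hydrogenation (RuCl(p-cymene)[(R,R)-TsDPEN], HCO2H/Et3N) should reduce only the unhindered benzoyl carbonyl, giving the β-hydroxy ketone (3R)-1-[4,6-bis(benzyloxy)-3-(D-benzyl)-5-(T-benzyl)-2-hydroxyphenyl]-3-hydroxy-3-phenylpropan-1-one F4. Intramolecular Mitsunobu etherification (PPh3, diisopropyl azodicarboxylate, THF, 0 °C) with inversion at the carbinol carbon should then give the 2S ring of 21.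

**Further compounds**

F1 | step 14 | (E)-3-(dimethylamino)-1-[4,6-bis(benzyloxy)-3-(D-benzyl)-5-(T-benzyl)-2-hydroxyphenyl]prop-2-en-1-one | CN(C)/C=C/C(=O)c1c(O)c(Cc2cc(Cc3ccccc3OCc3ccccc3)ccc2OCc2ccccc2)c(OCc2ccccc2)c(Cc2cc(Cc3cc(Cc4ccccc4OCc4ccccc4)ccc3OCc3ccccc3)ccc2OCc2ccccc2)c1OCc1ccccc1
F2 | step 14 | 5,7-bis(benzyloxy)-8-(D-benzyl)-6-(T-benzyl)-4H-chromen-4-one | O=c1ccoc2c(Cc3cc(Cc4ccccc4OCc4ccccc4)ccc3OCc3ccccc3)c(OCc3ccccc3)c(Cc3cc(Cc4cc(Cc5ccccc5OCc5ccccc5)ccc4OCc4ccccc4)ccc3OCc3ccccc3)c(OCc3ccccc3)c12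
F0 | step 11 | none | none
F3 | step 13 | 1-[4,6-bis(benzyloxy)-3-(D-benzyl)-5-(T-benzyl)-2-hydroxyphenyl]-3-phenylpropane-1,3-dione | O=C(CC(=O)c1ccccc1)c1c(O)c(Cc2cc(Cc3ccccc3OCc3ccccc3)ccc2OCc2ccccc2)c(OCc2ccccc2)c(Cc2cc(Cc3cc(Cc4ccccc4OCc4ccccc4)ccc3OCc3ccccc3)ccc2OCc2ccccc2)c1OCc1ccccc1
F4 | step 13 | (3R)-1-[4,6-bis(benzyloxy)-3-(D-benzyl)-5-(T-benzyl)-2-hydroxyphenyl]-3-hydroxy-3-phenylpropan-1-one | O=C(C[C@@H](O)c1ccccc1)c1c(O)c(Cc2cc(Cc3ccccc3OCc3ccccc3)ccc2OCc2ccccc2)c(OCc2ccccc2)c(Cc2cc(Cc3cc(Cc4ccccc4OCc4ccccc4)ccc3OCc3ccccc3)ccc2OCc2ccccc2)c1OCc1ccccc1
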